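**Strategy**

Everything rests on disconnecting the bond between the quaternary, methoxy-bearing ring carbon C4 of the cyclohexa-2,5-dienone and C2 of the 1-arylpropenyl side chain. C4 is read as a former quinone carbonyl: in 2-methoxy-5-propenyl-1,4-benzoquinone only the carbonyl flanked by the C–OMe carbon is neither a vinylogous ester nor shielded by the propenyl group. In the key step an (E)-alkenylzinc reagent, made in the same flask by syn-hydrozirconation of 1-(3,4-dimethoxyphenyl)propyne, adds to that carbonyl under a chiral titanium catalyst; one operation forms the C–C bond, fixes the (E)-trisubstituted alkene and sets the (S)-carbinol centre. O-Methylation then gives the target.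

Key step: step 4

Assumption: the sense of induction of the titanium catalyst on a quinone acceptor cannot be predicted with confidence; "the chiral ligand" means the enantiomer of the bis(sulfonamide) diol that delivers the alkenyl group to the Si face of the attacked carbonyl (both enantiomers are accessible).

Remark: in the SMILES of zirconium compounds the η5-cyclopentadienyl rings are written as σ-bonded C5H5 groups.

**Route**

Step 1
Reactants: 1 1-bromo-2,4,5-trimethoxybenzene
Product: 2 2-bromo-5-methoxycyclohexa-2,5-diene-1,4-dione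
Conditions: (NH4)2Ce(NO3)6 (2.5 equiv), MeCN/H2O, 0 °C to rt
Reagents that add atoms: water, O
Why: Oxidative demethylation with ceric ammonium nitrate: the arene radical cation takes up water at the two para-related methoxy carbons (C2 and C5) and loses methanol, which should give the p-quinone and leave the bromine and the third methoxy group in place.

Step 2
Reactants: 2 2-bromo-5-methoxycyclohexa-2,5-diene-1,4-dione; 3 (E)-prop-1-en-1-ylboronic acid
Product: 4 2-methoxy-5-[(E)-prop-1-en-1-yl]cyclohexa-2,5-diene-1,4-dione
Conditions: Pd(dppf)Cl2 (5 mol %), K2CO3, degassed THF/H2O, 45 °C; product used without storage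
Reagents that add atoms: none
Why: Suzuki–Miyaura coupling: the C–Br bond of the bromoquinone is a vinylogous acyl bromide that should add readily to Pd(0), and transmetalation and reductive elimination transfer the propenyl group with retention of its (E) geometry.

Step 3
Reactants: 5 4-ethynyl-1,2-dimethoxybenzene
Product: 7 1,2-dimethoxy-4-(prop-1-yn-1-yl)benzene, via lithium acetylide 6 (not isolated)
Conditions: n-BuLi, THF, −78 °C; MeI, −78 °C to rt
Reagents that add atoms: iodomethane, CI
Why: Deprotonation of the terminal alkyne followed by SN2 methylation of the lithium acetylide (acetylide alkylation).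

Step 4
Reactants: 7 1,2-dimethoxy-4-(prop-1-yn-1-yl)benzene; 4 2-methoxy-5-[(E)-prop-1-en-1-yl]cyclohexa-2,5-diene-1,4-dione
Product: 10 (S)-4-hydroxy-5-methoxy-4-[(E)-1-(3,4-dimethoxyphenyl)prop-1-en-2-yl]-2-[(E)-prop-1-en-1-yl]cyclohexa-2,5-dien-1-one, via alkenylzirconocene chloride 8 (not isolated), via alkenyl(methyl)zinc 9 (not isolated)
Conditions: 7 (1.6 equiv), Cp2Zr(H)Cl (1.5 equiv), CH2Cl2, rt; solvent exchange to toluene; Me2Zn (1.5 equiv), −78 °C; then the chiral ligand [trans-cyclohexane-1,2-diamine bis(exo-2-hydroxy-10-camphorsulfonamide), 10 mol %], Ti(OiPr)4 (1.2 equiv), slow addition of 4 (1.0 equiv), toluene, −20 to 0 °C; aq NH4Cl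
Reagents that add atoms: none
Why: Proposed new method: syn-hydrozirconation of 7 should place zirconium on the methyl-bearing alkyne carbon (distal to the aryl group) with hydrogen cis to it, and Zr-to-Zn exchange with Me2Zn followed by Zn-to-Ti exchange should give a chiral bis(sulfonamide)diolato-titanium alkenyl that binds the C1 carbonyl oxygen of 4 (quinone numbering: C1=O, C2–OMe, C4=O, C5–propenyl; the C2–OMe oxygen can act as a second donor) and transfers the alkenyl group to the carbonyl carbon with retention of the (E) geometry throughout. The closest known reaction type is the titanium/bis(sulfonamide)diol-catalysed enantioselective addition of alkenylzinc reagents, made by hydrozirconation and zinc transmetalation, to ketones including cyclic conjugated enones; what is new is a p-benzoquinone carbonyl as the acceptor. No ring is closed. The new stereocentre (quinone C1, which becomes C4 of 10) is set by the catalyst, which must tell the C(OMe)= flank from the CH= flank and deliver the alkenyl group to the Si face (priorities O > C2 > C6) to give (S). The step needs site selectivity between the two carbonyls and 1,2- over conjugate addition: the C4 carbonyl of 4 is a vinylogous ester (C2(OMe)=C3–C4=O) and is shielded by the propenyl group on C5, whereas C1 is the most electrophilic and least hindered carbonyl carbon, and a titanium-bound alkenyl group is a hard, weakly reducing 1,2-nucleophile. The sp2 alkenyl group should transfer much faster than the methyl group on zinc, and the slight excess of alkyne over Cp2Zr(H)Cl should leave no Zr–H to reduce the quinone.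

Step 5
Reactants: 10 (S)-4-hydroxy-5-methoxy-4-[(E)-1-(3,4-dimethoxyphenyl)prop-1-en-2-yl]-2-[(E)-prop-1-en-1-yl]cyclohexa-2,5-dien-1-one
Product: 12 (S)-4,5-dimethoxy-4-[(E)-1-(3,4-dimethoxyphenyl)prop-1-en-2-yl]-2-[(E)-prop-1-en-1-yl]cyclohexa-2,5-dien-1-one, via sodium alkoxide 11 (not isolated)
Conditions: NaH, THF, 0 °C; MeI, 0 °C to rt
Reagents that add atoms: iodomethane, CI
Why: Williamson ether synthesis: irreversible deprotonation of the tertiary alcohol and SN2 attack on iodomethane; no bond to C4 is broken, so the (S) configuration should be kept.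

**Compound list**

1 | 1-bromo-2,4,5-trimethoxybenzene | COc1cc(OC)c(Br)cc1OC | starting material
2 | 2-bromo-5-methoxycyclohexa-2,5-diene-1,4-dione | COC1=CC(=O)C(Br)=CC1=O | intermediate
3 | (E)-prop-1-en-1-ylboronic acid | C/C=C/B(O)O | starting material
4 | 2-methoxy-5-[(E)-prop-1-en-1-yl]cyclohexa-2,5-diene-1,4-dione | C/C=C/C1=CC(=O)C(OC)=CC1=O | intermediate
5 | 4-ethynyl-1,2-dimethoxybenzene | C#Cc1ccc(OC)c(OC)c1 | starting material
6 | lithium (3,4-dimethoxyphenyl)acetylide | [Li]C#Cc1ccc(OC)c(OC)c1 | intermediate
7 | 1,2-dimethoxy-4-(prop-1-yn-1-yl)benzene | CC#Cc1ccc(OC)c(OC)c1 | intermediate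
8 | chlorobis(cyclopentadienyl)[(E)-1-(3,4-dimethoxyphenyl)prop-1-en-2-yl]zirconium | Cl[Zr](C1C=CC=C1)(C1C=CC=C1)/C(C)=C/c1ccc(OC)c(OC)c1 | intermediate
9 | [(E)-1-(3,4-dimethoxyphenyl)prop-1-en-2-yl](methyl)zinc | C[Zn]/C(C)=C/c1ccc(OC)c(OC)c1 | intermediate
10 | (S)-4-hydroxy-5-methoxy-4-[(E)-1-(3,4-dimethoxyphenyl)prop-1-en-2-yl]-2-[(E)-prop-1-en-1-yl]cyclohexa-2,5-dien-1-one | C/C=C/C1=C[C@](O)(/C(C)=C/c2ccc(OC)c(OC)c2)C(OC)=CC1=O | intermediate
11 | sodium alkoxide of 10 | C/C=C/C1=C[C@]([O-])(/C(C)=C/c2ccc(OC)c(OC)c2)C(OC)=CC1=O.[Na+] | intermediate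
12 | (S)-4,5-dimethoxy-4-[(E)-1-(3,4-dimethoxyphenyl)prop-1-en-2-yl]-2-[(E)-prop-1-en-1-yl]cyclohexa-2,5-dien-1-one | C/C=C/C1=C[C@](OC)(/C(C)=C/c2ccc(OC)c(OC)c2)C(OC)=CC1=O | target

**Summary**

Total step count: 5. Longest linear sequence: 4 steps (1 → 2 → 4 → 10 → 12; steps 1, 2, 4, 5).

**Steps most likely to fail**

1. Step 4 (proposed new method). Three processes threaten it. Electron transfer from the organometallic species to the quinone, or an uncatalysed racemic addition, may outrun the catalysed pathway. The hydrozirconation may not be fully regioselective without excess hydride. The catalyst may discriminate poorly between the two sp2 flanks of the carbonyl. The fallback uses known chemistry, sets out from 7 and 4 and comes back at 10. Hydrozirconation of 7 to 8 followed by iodinolysis should give (E)-4-(2-iodoprop-1-en-1-yl)-1,2-dimethoxybenzene F1, which is purified free of any regioisomer. Iodine–lithium exchange (t-BuLi, Et2O, −78 °C) should give the configurationally stable [(Z)-1-(3,4-dimethoxyphenyl)prop-1-en-2-yl]lithium F2. Its 1,2-addition to the non-vinylogous carbonyl of 4 at −78 °C, an established reaction of organolithiums with alkoxyquinones, should give the lithium alkoxide of the racemic quinol F3 and, after aqueous work-up, the racemic quinol F4. Preparative chromatography on a chiral stationary phase then separates 10 from the (R)-4-hydroxy-5-methoxy-4-[(E)-1-(3,4-dimethoxyphenyl)prop-1-en-2-yl]-2-[(E)-prop-1-en-1-yl]cyclohexa-2,5-dien-1-one F5.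

2. Step 2. The quinone may decompose under the basic aqueous conditions, it may oxidise Pd(0) and the phosphine, and the alkenylquinone may dimerise by Diels–Alder reaction during coupling or handling. The fallback changes the order of events, sets out from 2 and comes back at 12. Bromoquinone 2 is joined with 7 under the conditions of step 4 (via 8 and 9) to give (S)-2-bromo-4-hydroxy-5-methoxy-4-[(E)-1-(3,4-dimethoxyphenyl)prop-1-en-2-yl]cyclohexa-2,5-dien-1-one F6. Deprotonation with NaH gives the sodium alkoxide of the bromoquinol F7, and iodomethane converts it into (S)-2-bromo-4,5-dimethoxy-4-[(E)-1-(3,4-dimethoxyphenyl)prop-1-en-2-yl]cyclohexa-2,5-dien-1-one F8. The propenyl group is then introduced last by Suzuki–Miyaura coupling of this α-bromoenone with 3 (Pd(dppf)Cl2, K2CO3, THF/H2O), a robust substrate class for the coupling.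

3. Step 5. The hindered tertiary alkoxide may add in conjugate fashion to the dienone of a second molecule, or alkylation of the shielded oxygen may stall. The fallback changes the mode of activation, sets out from 10 and comes back at 12. The neutral alcohol is methylated by an electrophilic oxonium donor (trimethyloxonium tetrafluoroborate, 1,8-bis(dimethylamino)naphthalene, CH2Cl2, 0 °C), so that no free alkoxide is formed. No new compound arises on the way.

**Further compounds**

F1 | step 4 | (E)-4-(2-iodoprop-1-en-1-yl)-1,2-dimethoxybenzene | I/C(C)=C/c1ccc(OC)c(OC)c1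
F2 | step 4 | [(Z)-1-(3,4-dimethoxyphenyl)prop-1-en-2-yl]lithium | [Li]/C(C)=C/c1ccc(OC)c(OC)c1
F3 | step 4 | lithium alkoxide of the racemic quinol | C/C=C/C1=CC([O-])(/C(C)=C/c2ccc(OC)c(OC)c2)C(OC)=CC1=O.[Li+]
F4 | step 4 | racemic 4-hydroxy-5-methoxy-4-[(E)-1-(3,4-dimethoxyphenyl)prop-1-en-2-yl]-2-[(E)-prop-1-en-1-yl]cyclohexa-2,5-dien-1-one | C/C=C/C1=CC(O)(/C(C)=C/c2ccc(OC)c(OC)c2)C(OC)=CC1=O
F5 | step 4 | (R)-4-hydroxy-5-methoxy-4-[(E)-1-(3,4-dimethoxyphenyl)prop-1-en-2-yl]-2-[(E)-prop-1-en-1-yl]cyclohexa-2,5-dien-1-one | C/C=C/C1=C[C@@](O)(/C(C)=C/c2ccc(OC)c(OC)c2)C(OC)=CC1=O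
F6 | step 2 | (S)-2-bromo-4-hydroxy-5-methoxy-4-[(E)-1-(3,4-dimethoxyphenyl)prop-1-en-2-yl]cyclohexa-2,5-dien-1-one | BrC1=C[C@](O)(/C(C)=C/c2ccc(OC)c(OC)c2)C(OC)=CC1=O
F7 | step 2 | sodium alkoxide of the bromoquinol | BrC1=C[C@]([O-])(/C(C)=C/c2ccc(OC)c(OC)c2)C(OC)=CC1=O.[Na+]
F8 | step 2 | (S)-2-bromo-4,5-dimethoxy-4-[(E)-1-(3,4-dimethoxyphenyl)prop-1-en-2-yl]cyclohexa-2,5-dien-1-one | BrC1=C[C@](OC)(/C(C)=C/c2ccc(OC)c(OC)c2)C(OC)=CC1=O
F0 | step 5 | none | none
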